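**Retrosynthetic overview**
1. Ester C–O bond: target ⇒ azulenetriol core + O-silylated 4-hydroxybenzoyl chloride (from 4-bromophenol); only the secondary C4–OH can be acylated.
2. Cycloheptene ring (closed last): C6–C7 bond and the C6 carbinol by a Ni-catalysed reductive coupling of a (Z)-alkenyl iodide with a tethered methyl ketone.
3. (Z)-Alkenyl iodide ⇐ (Z)-vinylsilane (ipso-iodination); C3 carbinol ⇐ isopropyl-cerium addition to the cyclopentanone.
4. Cyclopentanone carrying C8a, C3a and C4 ⇐ one-pot union of three pieces: Cu-catalysed asymmetric conjugate addition of a (Z)-silylvinyl alane to 3-methylcyclopent-2-enone, then aluminium-enolate aldol with 3,3-dimethoxybutanal.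
5. Ring order: cyclopentane (bought as the enone) first, cycloheptene second; the three side pieces are made in parallel.

Assumption: ring positions are cited with the azulene numbering of the target (C1 to C8a), and "matched" ligand antipodes are those that give the configurations drawn.

**Route**

Step 1
Reactants: 1 ethynyltrimethylsilane
Product: 3 (iodoethynyl)trimethylsilane, via lithium (trimethylsilyl)acetylide 2 (not isolated)
Conditions: n-BuLi (1.05 equiv), THF, −78 °C; then I2 (1.05 equiv), −78 °C → rt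
Reagents that add atoms: iodine (II)
Why: Deprotonation of the terminal alkyne and electrophilic iodination of the lithium acetylide is the standard route to a 1-iodoalkyne.

Step 2
Reactants: 3 (iodoethynyl)trimethylsilane
Product: 4 [(Z)-2-iodoethenyl]trimethylsilane
Conditions: 2-nitrobenzenesulfonyl hydrazide (NBSH, 2.5 equiv), Et3N, THF/i-PrOH 1:1, rt, 16 h
Reagents that add atoms: none
Why: Diimide generated from NBSH transfers H2 syn to the iodoalkyne without touching the C–I bond, so the cis-reduction gives the (Z)-iodoalkene.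

Step 3
Reactants: 5 methyl 3-oxobutanoate
Product: 6 methyl 3,3-dimethoxybutanoate
Conditions: HC(OMe)3 (1.5 equiv), MeOH, p-TsOH (1 mol %), rt; NaOMe quench before concentration
Reagents that add atoms: trimethyl orthoformate (COC(OC)OC)
Why: Acid-catalysed ketalisation with the orthoformate as water scavenger masks the ketone as its dimethyl ketal.

Step 4
Reactants: 6 methyl 3,3-dimethoxybutanoate
Product: 7 3,3-dimethoxybutanal
Conditions: DIBAL-H (1.1 equiv), CH2Cl2, −78 °C; MeOH then aq. Rochelle salt; used at once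
Reagents that add atoms: none
Why: DIBAL-H half-reduction at −78 °C stops at the chelated aluminium hemiacetal, which releases the aldehyde on work-up.

Step 5
Reactants: 4 [(Z)-2-iodoethenyl]trimethylsilane, 7 3,3-dimethoxybutanal, 8 3-methylcyclopent-2-en-1-one
Product: 12 (2S,3S)-2-[(1S)-1-hydroxy-3,3-dimethoxybutyl]-3-methyl-3-[(Z)-2-(trimethylsilyl)ethenyl]cyclopentan-1-one, via [(Z)-2-(trimethylsilyl)ethenyl]lithium 9 (not isolated), via dimethyl[(Z)-2-(trimethylsilyl)ethenyl]alumane 10 (not isolated), via dimethylaluminium (3S)-3-methyl-3-[(Z)-2-(trimethylsilyl)ethenyl]cyclopent-1-en-1-olate 11 (not isolated)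
Conditions: 4 (1.3 equiv), t-BuLi (2.6 equiv), Et2O, −78 °C; Me2AlCl (1.3 equiv), −78 → −30 °C; add to 8, Cu(OTf)2 (5 mol %), chiral sulfonate–NHC·Ag(I) complex (2.5 mol %, antipode giving the 3S adduct), THF, −50 °C, 12 h; then 7 (1.5 equiv), −78 °C, 2 h; aq. Rochelle salt
Reagents that add atoms: none
Why: Iodine–lithium exchange and Li→Al transmetalation keep the Z geometry, the Cu-catalysed asymmetric conjugate addition of the alkenylalane sets the quaternary C8a centre under ligand control, and the regiodefined (E)-aluminium enolate adds to 7 through a Zimmerman–Traxler chair on the face anti to the bulky (Z)-silylvinyl group (cis to the methyl), giving the anti aldol with the C3a and C4 configurations of the target.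

Step 6
Reactants: 12 (2S,3S)-2-[(1S)-1-hydroxy-3,3-dimethoxybutyl]-3-methyl-3-[(Z)-2-(trimethylsilyl)ethenyl]cyclopentan-1-one
Product: 14 (1R,2S,3S)-2-[(1S)-1-hydroxy-3-oxobutyl]-3-methyl-1-(propan-2-yl)-3-[(Z)-2-(trimethylsilyl)ethenyl]cyclopentan-1-ol, via (1R,2S,3S)-2-[(1S)-1-hydroxy-3,3-dimethoxybutyl]-3-methyl-1-(propan-2-yl)-3-[(Z)-2-(trimethylsilyl)ethenyl]cyclopentan-1-ol 13 (not isolated)
Conditions: i-PrMgCl (4 equiv), anhydrous CeCl3 (4 equiv), THF, −78 → −40 °C; then 0.5 M aq. HCl/THF, 0 °C, 30 min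
Reagents that add atoms: isopropylmagnesium chloride (CC(C)[Mg]Cl); water (O)
Why: The weakly basic organocerium reagent adds 1,2 to the ketone from the face opposite the adjacent, cerium-chelated oxido side chain, which gives the 3R carbinol with OH cis to that chain, and the dilute-acid work-up hydrolyses the dimethyl ketal (organocerium addition, acetal hydrolysis).

Step 7
Reactants: 14 (1R,2S,3S)-2-[(1S)-1-hydroxy-3-oxobutyl]-3-methyl-1-(propan-2-yl)-3-[(Z)-2-(trimethylsilyl)ethenyl]cyclopentan-1-ol
Product: 15 (1R,2S,3S)-2-[(1S)-1-hydroxy-3-oxobutyl]-3-[(Z)-2-iodoethenyl]-3-methyl-1-(propan-2-yl)cyclopentan-1-ol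
Conditions: NIS (1.3 equiv), (CF3)2CHOH, 0 °C, dark, 15 min; aq. Na2S2O3
Reagents that add atoms: N-iodosuccinimide (O=C1CCC(=O)N1I)
Why: ipso-Iododesilylation of the vinylsilane with NIS in HFIP proceeds with retention of the Z geometry, and the hydroxyls on the opposite ring face cannot cyclise onto the iodonium.

Step 8
Reactants: 15 (1R,2S,3S)-2-[(1S)-1-hydroxy-3-oxobutyl]-3-[(Z)-2-iodoethenyl]-3-methyl-1-(propan-2-yl)cyclopentan-1-ol
Product: 16 (3R,3aS,4S,6R,8aR)-6,8a-dimethyl-3-(propan-2-yl)-1,2,3,3a,4,5,6,8a-octahydroazulene-3,4,6-triol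
Conditions: NiBr2·glyme (10 mol %), chiral t-Bu-PyOX (12 mol %, matched antipode), Zn dust (3 equiv), DMA/THF, 0.02 M, 25 °C; aq. Rochelle salt
Reagents that add atoms: none
Why: Proposed new method: a ligated Ni(0) adds oxidatively to the (Z)-alkenyl iodide with retention, the methyl ketone, held by a Zn(II) bridge to the C4 hydroxyl, inserts into the Ni–C(sp2) bond (1,2-migratory insertion) to close the seven-membered ring, alkoxide transfer to Zn(II) and reduction by Zn(0) turn the nickel over, and the bridged chelate reinforced by the chiral ligand forces the new C6–O bond cis to C4–O (6R); the closest known reactions are Ni-catalysed reductive cyclisations of aryl or alkenyl halides onto ketones that give five- and six-membered tertiary alcohols, and the Nozaki–Hiyama–Kishi reaction.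

Step 9
Reactants: 17 4-bromophenol
Product: 18 (4-bromophenoxy)(tert-butyl)dimethylsilane
Conditions: TBSCl (1.1 equiv), imidazole (2 equiv), DMF, rt
Reagents that add atoms: tert-butyldimethylsilyl chloride (CC(C)(C)[Si](C)(C)Cl)
Why: Imidazole-assisted silylation protects the phenol for the organolithium step.

Step 10
Reactants: 18 (4-bromophenoxy)(tert-butyl)dimethylsilane
Product: 20 4-[(tert-butyldimethylsilyl)oxy]benzoic acid, via {4-[(tert-butyldimethylsilyl)oxy]phenyl}lithium 19 (not isolated)
Conditions: n-BuLi (1.05 equiv), THF, −78 °C; CO2; cold 1 M HCl to pH 4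
Reagents that add atoms: carbon dioxide (O=C=O)
Why: Bromine–lithium exchange and carboxylation of the aryllithium give the acid, and the para silyl ether cannot undergo retro-Brook migration.

Step 11
Reactants: 20 4-[(tert-butyldimethylsilyl)oxy]benzoic acid
Product: 21 4-[(tert-butyldimethylsilyl)oxy]benzoyl chloride
Conditions: (COCl)2 (1.2 equiv), DMF (cat.), CH2Cl2, 0 °C → rt; evaporate
Reagents that add atoms: oxalyl chloride (O=C(Cl)C(Cl)=O)
Why: Vilsmeier-catalysed acid chloride formation proceeds under conditions the aryl silyl ether tolerates.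

Step 12
Reactants: 16 (3R,3aS,4S,6R,8aR)-6,8a-dimethyl-3-(propan-2-yl)-1,2,3,3a,4,5,6,8a-octahydroazulene-3,4,6-triol, 21 4-[(tert-butyldimethylsilyl)oxy]benzoyl chloride
Product: 22 (3R,3aS,4S,6R,8aR)-3,6-dihydroxy-6,8a-dimethyl-3-(propan-2-yl)-1,2,3,3a,4,5,6,8a-octahydroazulen-4-yl 4-[(tert-butyldimethylsilyl)oxy]benzoate
Conditions: 21 (1.3 equiv), Et3N (3 equiv), DMAP (0.3 equiv), CH2Cl2, 0 °C → rt
Reagents that add atoms: none
Why: DMAP-catalysed acylation is selective for the only secondary hydroxyl because the two tertiary alcohols do not react (nucleophilic-catalysis esterification).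

Step 13
Reactants: 22 (3R,3aS,4S,6R,8aR)-3,6-dihydroxy-6,8a-dimethyl-3-(propan-2-yl)-1,2,3,3a,4,5,6,8a-octahydroazulen-4-yl 4-[(tert-butyldimethylsilyl)oxy]benzoate
Product: 23 (3R,3aS,4S,6R,8aR)-3,6-dihydroxy-6,8a-dimethyl-3-(propan-2-yl)-1,2,3,3a,4,5,6,8a-octahydroazulen-4-yl 4-hydroxybenzoate
Conditions: TBAF (1.1 equiv), AcOH (1.2 equiv), THF, 0 °C
Reagents that add atoms: none
Why: Buffered fluoride cleaves the phenolic silyl ether quickly at 0 °C without ester cleavage or ionisation of the tertiary allylic alcohol.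

**Compound list**
1 | ethynyltrimethylsilane | C#C[Si](C)(C)C | starting material
2 | lithium (trimethylsilyl)acetylide | [Li]C#C[Si](C)(C)C | intermediate
3 | (iodoethynyl)trimethylsilane | IC#C[Si](C)(C)C | intermediate
4 | [(Z)-2-iodoethenyl]trimethylsilane | I/C=C\[Si](C)(C)C | intermediate
5 | methyl 3-oxobutanoate | CC(=O)CC(=O)OC | starting material
6 | methyl 3,3-dimethoxybutanoate | COC(=O)CC(C)(OC)OC | intermediate
7 | 3,3-dimethoxybutanal | O=CCC(C)(OC)OC | intermediate
8 | 3-methylcyclopent-2-en-1-one | CC1=CC(=O)CC1 | starting material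
9 | [(Z)-2-(trimethylsilyl)ethenyl]lithium | [Li]/C=C\[Si](C)(C)C | intermediate
10 | dimethyl[(Z)-2-(trimethylsilyl)ethenyl]alumane | C[Al](C)/C=C\[Si](C)(C)C | intermediate
11 | dimethylaluminium (3S)-3-methyl-3-[(Z)-2-(trimethylsilyl)ethenyl]cyclopent-1-en-1-olate | C[Al](C)OC1=C[C@@](C)(/C=C\[Si](C)(C)C)CC1 | intermediate
12 | (2S,3S)-2-[(1S)-1-hydroxy-3,3-dimethoxybutyl]-3-methyl-3-[(Z)-2-(trimethylsilyl)ethenyl]cyclopentan-1-one | O=C1CC[C@](C)(/C=C\[Si](C)(C)C)[C@H]1[C@@H](O)CC(C)(OC)OC | intermediate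
13 | (1R,2S,3S)-2-[(1S)-1-hydroxy-3,3-dimethoxybutyl]-3-methyl-1-(propan-2-yl)-3-[(Z)-2-(trimethylsilyl)ethenyl]cyclopentan-1-ol | CC(C)[C@]1(O)CC[C@](C)(/C=C\[Si](C)(C)C)[C@H]1[C@@H](O)CC(C)(OC)OC | intermediate
14 | (1R,2S,3S)-2-[(1S)-1-hydroxy-3-oxobutyl]-3-methyl-1-(propan-2-yl)-3-[(Z)-2-(trimethylsilyl)ethenyl]cyclopentan-1-ol | CC(C)[C@]1(O)CC[C@](C)(/C=C\[Si](C)(C)C)[C@H]1[C@@H](O)CC(C)=O | intermediate
15 | (1R,2S,3S)-2-[(1S)-1-hydroxy-3-oxobutyl]-3-[(Z)-2-iodoethenyl]-3-methyl-1-(propan-2-yl)cyclopentan-1-ol | CC(C)[C@]1(O)CC[C@](C)(/C=C\I)[C@H]1[C@@H](O)CC(C)=O | intermediate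
16 | (3R,3aS,4S,6R,8aR)-6,8a-dimethyl-3-(propan-2-yl)-1,2,3,3a,4,5,6,8a-octahydroazulene-3,4,6-triol | CC(C)[C@]1(O)CC[C@]2(C)C=C[C@](C)(O)C[C@H](O)[C@H]21 | intermediate
17 | 4-bromophenol | Oc1ccc(Br)cc1 | starting material
18 | (4-bromophenoxy)(tert-butyl)dimethylsilane | CC(C)(C)[Si](C)(C)Oc1ccc(Br)cc1 | intermediate
19 | {4-[(tert-butyldimethylsilyl)oxy]phenyl}lithium | [Li]c1ccc(O[Si](C)(C)C(C)(C)C)cc1 | intermediate
20 | 4-[(tert-butyldimethylsilyl)oxy]benzoic acid | CC(C)(C)[Si](C)(C)Oc1ccc(cc1)C(O)=O | intermediate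
21 | 4-[(tert-butyldimethylsilyl)oxy]benzoyl chloride | CC(C)(C)[Si](C)(C)Oc1ccc(cc1)C(Cl)=O | intermediate
22 | (3R,3aS,4S,6R,8aR)-3,6-dihydroxy-6,8a-dimethyl-3-(propan-2-yl)-1,2,3,3a,4,5,6,8a-octahydroazulen-4-yl 4-[(tert-butyldimethylsilyl)oxy]benzoate | CC(C)[C@]1(O)CC[C@]2(C)C=C[C@](C)(O)C[C@H](OC(=O)c3ccc(O[Si](C)(C)C(C)(C)C)cc3)[C@H]21 | intermediate
23 | (3R,3aS,4S,6R,8aR)-3,6-dihydroxy-6,8a-dimethyl-3-(propan-2-yl)-1,2,3,3a,4,5,6,8a-octahydroazulen-4-yl 4-hydroxybenzoate | CC(C)[C@]1(O)CC[C@]2(C)C=C[C@](C)(O)C[C@H](OC(=O)c3ccc(O)cc3)[C@H]21 | target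

**Step count**
Total: 13 steps. Longest linear sequence: 8 steps (1 → 2 → 5 → 6 → 7 → 8 → 12 → 13; the branch 3 → 4 → 5 … is equally long), which is 62 % of the total.

**Three steps most likely to fail, with fallbacks**

Step 5 (three-component coupling). The risks are the ee of the conjugate addition of a (Z)-silylvinyl alane to a cyclopentenone, the facial bias exerted by the silylvinyl group in the aldol, and the fragility of aldehyde 7. The fallback sets out from 4 and 8 and comes back at 12. The same Cu-catalysed conjugate addition of alane 10 is run alone and enolate 11 is quenched with TMSCl/Et3N, so that the silyl enol ether trimethyl({(3S)-3-methyl-3-[(Z)-2-(trimethylsilyl)ethenyl]cyclopent-1-en-1-yl}oxy)silane F1 is isolated. The ee can be measured at this stage and, if needed, raised by preparative chiral chromatography. MeLi (THF, 0 °C) then cleaves F1 to the regiodefined lithium (3S)-3-methyl-3-[(Z)-2-(trimethylsilyl)ethenyl]cyclopent-1-en-1-olate F2, which is treated with 7 at −78 °C in a separate, closed-transition-state lithium aldol to give 12. Residual minor enantiomer can also be removed later by recrystallising triol 16.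

Step 6 (isopropyl addition). The ketone is hindered on the attack face by the 1,3-related silylvinyl group, and enolisation, β-hydride reduction or retro-aldol/E1cB loss of the oxido side chain may compete. The fallback sets out from 12 and comes back at 13. The smaller, non-reducing sp2 nucleophile 2-propenylmagnesium bromide/CeCl3 (THF, −78 °C) gives (1S,2S,3S)-2-[(1S)-1-hydroxy-3,3-dimethoxybutyl]-3-methyl-1-(prop-1-en-2-yl)-3-[(Z)-2-(trimethylsilyl)ethenyl]cyclopentan-1-ol F3. Hydrogen-atom-transfer hydrogenation (Mn(dpm)3 cat., PhSiH3, TBHP, i-PrOH, rt), which is selective for the 1,1-disubstituted alkene over the (Z)-vinylsilane, then gives 13, and 13 is hydrolysed to 14 exactly as in step 6.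

Step 8 (new Ni-catalysed alkenyl iodide–ketone cyclisation). Possible failures are protodeiodination by the free hydroxyls, dimerisation, slow carbonyl insertion for a seven-membered ring, or the wrong C6 epimer. Hydroxy ketone 15 may also sit partly as its cyclic hemiketal with the C3–OH; this is reversible. The fallback sets out from 15 and comes back at 16 and uses known chemistry: an intramolecular Nozaki–Hiyama–Kishi reaction (CrCl2 6 equiv, NiCl2 2 mol %, degassed DMSO/THF, rt, high dilution). This replaces the catalytic, ligand-controlled nickel insertion by a stoichiometric alkenylchromium(III) carbonyl addition that relies only on the C4-hydroxyl/ketone chelate for the cis-diol outcome. It makes no new compound (F0).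

**Further compounds**
F1 | step 5 | trimethyl({(3S)-3-methyl-3-[(Z)-2-(trimethylsilyl)ethenyl]cyclopent-1-en-1-yl}oxy)silane | C[Si](C)(C)OC1=C[C@@](C)(/C=C\[Si](C)(C)C)CC1
F2 | step 5 | lithium (3S)-3-methyl-3-[(Z)-2-(trimethylsilyl)ethenyl]cyclopent-1-en-1-olate | [Li]OC1=C[C@@](C)(/C=C\[Si](C)(C)C)CC1
F3 | step 6 | (1S,2S,3S)-2-[(1S)-1-hydroxy-3,3-dimethoxybutyl]-3-methyl-1-(prop-1-en-2-yl)-3-[(Z)-2-(trimethylsilyl)ethenyl]cyclopentan-1-ol | CC(=C)[C@]1(O)CC[C@](C)(/C=C\[Si](C)(C)C)[C@H]1[C@@H](O)CC(C)(OC)OC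
F0 | step 8 | none | none
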